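**Retrosynthetic overview**

1. Epicalyxin B (18) comes from its penta-MOM ether 17. The chalcone C1'–C(=O) bond of 17 is made from the ring-A aryllithium (from iodide 15) and Weinreb amide 6, and 15 from 14 by iodination at the only free ring-A position.
2. Key disconnection: 14 is assembled from aldehyde 9, (E)-diene 4 and ring-A arylzinc 13 in one nickel-catalysed 1,4-arylative three-component coupling. It makes the C3–C4 and C7–ring A bonds, the 5E alkene and both stereocentres (3S, 7R).
3. Enabling feature: C4–C5=C6–C7 is an (E)-but-2-ene-1,4-diyl unit, a 1,3-diene in disguise. C4 carries the carbinol carbon C3, C7 carries ring A and a 4-hydroxyphenyl ring, and the two stereocentres sit 1,5 across the alkene. Ring A before acylation is a 2,6-dioxygenated 4-methoxyphenyl group with local twofold symmetry, so it has one metalation site (between the two oxygens) and one acylation site.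
4. Rings: none is built. Ring A comes from 5-methoxyresorcinol, the C7 and chalcone 4-hydroxyphenyl rings from 4-hydroxybenzaldehyde, and the C1 ring from methyl 3-(4-hydroxyphenyl)propanoate.

Key step: step 7

Remark on the chemistry: the heptane chain is numbered C1 (ArCH2) to C7 (diarylmethine). The given SMILES reads as 3S, 5E, 7R. All phenols are carried as MOM ethers.

**Route**

Step 1
Reactants: 1 4-hydroxybenzaldehyde
Product: 2 4-(methoxymethoxy)benzaldehyde
Conditions: NaH, MOMCl, DMF, 0 °C → rt
Reagents that add atoms: chloromethyl methyl ether (MOMCl), COCCl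
Why: O-alkylation of the sodium phenoxide (Williamson ether synthesis) should give the MOM acetal; no stereocentre is involved.

Step 2
Reactants: 2 4-(methoxymethoxy)benzaldehyde, 3 diethyl allylphosphonate
Product: 4 (E)-1-(buta-1,3-dien-1-yl)-4-(methoxymethoxy)benzene
Conditions: 3, n-BuLi, THF, −78 °C; HMPA; then 2, −78 °C → rt
Reagents that add atoms: none
Why: Horner–Wadsworth–Emmons olefination with the α-lithiated allylphosphonate should give the terminal diene with the E geometry typical of this reagent.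

Step 3
Reactants: 2 4-(methoxymethoxy)benzaldehyde, 5 diethyl [2-(methoxy(methyl)amino)-2-oxoethyl]phosphonate
Product: 6 (2E)-N-methoxy-3-[4-(methoxymethoxy)phenyl]-N-methylprop-2-enamide
Conditions: 5, NaH, THF, 0 °C; then 2, 0 °C → rt
Reagents that add atoms: none
Why: Horner–Wadsworth–Emmons olefination with a stabilised phosphonate anion is reliably E-selective with aromatic aldehydes.

Step 4
Reactants: 7 methyl 3-(4-hydroxyphenyl)propanoate
Product: 8 methyl 3-[4-(methoxymethoxy)phenyl]propanoate
Conditions: NaH, MOMCl, DMF, 0 °C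
Reagents that add atoms: chloromethyl methyl ether (MOMCl), COCCl
Why: Williamson O-alkylation of the phenoxide; the ester is not touched at 0 °C.

Step 5
Reactants: 8 methyl 3-[4-(methoxymethoxy)phenyl]propanoate
Product: 9 3-[4-(methoxymethoxy)phenyl]propanal
Conditions: iBu2AlH (1.05 equiv), CH2Cl2, −78 °C; aq. KNaC4H4O6
Reagents that add atoms: none
Why: Partial reduction of a methyl ester by iBu2AlH at low temperature stops at the aluminium hemiacetal, which gives the aldehyde on work-up.

Step 6
Reactants: 10 5-methoxybenzene-1,3-diol (5-methoxyresorcinol)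
Product: 11 1-methoxy-3,5-bis(methoxymethoxy)benzene
Conditions: NaH (2.2 equiv), MOMCl, DMF, 0 °C → rt
Reagents that add atoms: chloromethyl methyl ether (MOMCl), COCCl
Why: Double Williamson O-alkylation installs the two MOM groups that later direct the metalation.

Step 7
Reactants: 11 1-methoxy-3,5-bis(methoxymethoxy)benzene, 4 (E)-1-(buta-1,3-dien-1-yl)-4-(methoxymethoxy)benzene, 9 3-[4-(methoxymethoxy)phenyl]propanal
Product: 14 (3S,5E,7R)-7-[4-methoxy-2,6-bis(methoxymethoxy)phenyl]-1,7-bis[4-(methoxymethoxy)phenyl]hept-5-en-3-ol, via aryllithium 12 (not isolated), via arylzinc chloride 13 (not isolated)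
Conditions: 11, n-BuLi, THF, 0 °C; ZnCl2, 0 °C → rt; then 4, 9 (limiting, added last), Ni(cod)2 (10 mol%, zerovalent nickel), BINOL N,N-bis(1-phenylethyl)phosphoramidite (20 mol%; the diastereomer with the axis unlike both amine stereocentres, its enantiomer chosen for the (3S)-alcohol), THF, 0 °C → rt; aq. NH4Cl
Reagents that add atoms: none
Why: Proposed new method: lithiation of 11 between its two OMOM groups (cooperative directed ortho-metalation) and transmetalation give arylzinc 13; zerovalent nickel carrying the chiral phosphoramidite then joins the unsubstituted terminus of s-trans diene 4 to the zinc-activated carbonyl carbon of 9 by oxidative cyclization (C3–C4 bond) to an η3-allyl oxanickelacycle, ring A passes from zinc to nickel as the alkoxide passes to zinc, and C–C reductive elimination at the remote allyl terminus C7 releases 14 and zerovalent nickel. The closest known reaction types are the nickel-catalysed three-component 1,4-coupling of 1,3-dienes, aldehydes and diorganozincs and the nickel–phosphoramidite-catalysed enantio- and diastereoselective 1,4-silylative coupling of 1-aryl-1,3-dienes, aldehydes and a silylborane; transfer of a 2,6-dioxygenated aryl group to form a diarylmethine is the untested part. No ring of the product is closed; the only cycle is the transient five-membered oxanickelacycle, made by oxidative cyclization and opened by transmetalation. C3 (S) is set by the ligand in the oxidative cyclization, with the side chain of 9 on the face of the oxanickelacycle turned away from C6 (a model run shows which ligand enantiomer delivers 3S). C7 (R) is set by the same event, because the nickel atom that has chosen one face of the E-diene hands ring A to C7 on that face of the syn-η3-allyl, which in this model ties 7R to 3S when ring A comes from zinc and the 4-oxyphenyl ring from the diene. The step needs 1,4- and not 1,2-arylation, a 5E alkene and no direct aryl addition to 9: as in the known methyl, hydride and silyl transfers the group on nickel should go to the allyl terminus remote from the new C–C bond, the syn-allyl of the s-trans E-diene fixes 5E, and arylzinc chlorides add only slowly to aldehydes without catalysis.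

Step 8
Reactants: 14 (3S,5E,7R)-7-[4-methoxy-2,6-bis(methoxymethoxy)phenyl]-1,7-bis[4-(methoxymethoxy)phenyl]hept-5-en-3-ol
Product: 15 (3S,5E,7R)-7-[3-iodo-4-methoxy-2,6-bis(methoxymethoxy)phenyl]-1,7-bis[4-(methoxymethoxy)phenyl]hept-5-en-3-ol
Conditions: NIS (1.0 equiv), MeCN, 0 °C, dark
Reagents that add atoms: N-iodosuccinimide (NIS), O=C1CCC(=O)N1I
Why: Electrophilic aromatic iodination should take place on the 1,3,5-trioxygenated ring A, by far the most nucleophilic site, whose two free positions are equivalent by rotation about the C7–aryl bond, so one regioisomer is expected; the stereocentres are not involved.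

Step 9
Reactants: 15 (3S,5E,7R)-7-[3-iodo-4-methoxy-2,6-bis(methoxymethoxy)phenyl]-1,7-bis[4-(methoxymethoxy)phenyl]hept-5-en-3-ol, 6 (2E)-N-methoxy-3-[4-(methoxymethoxy)phenyl]-N-methylprop-2-enamide
Product: 17 (2E)-1-{3-[(1R,2E,5S)-5-hydroxy-1,7-bis[4-(methoxymethoxy)phenyl]hept-2-en-1-yl]-6-methoxy-2,4-bis(methoxymethoxy)phenyl}-3-[4-(methoxymethoxy)phenyl]prop-2-en-1-one, via lithium alkoxide aryllithium 16 (not isolated)
Conditions: t-BuLi (3.1 equiv), THF, −78 °C; then 6, −78 → 0 °C; aq. NH4Cl
Reagents that add atoms: none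
Why: Iodine–lithium exchange at −78 °C outruns deprotonation of the doubly benzylic C7–H (the first equivalent of t-BuLi only forms the C3 lithium alkoxide), and the aryllithium adds once to the carbonyl group of the Weinreb amide, whose chelated adduct gives the enone only on work-up (Weinreb ketone synthesis), so C3 and C7 stay as set.

Step 10
Reactants: 17 (2E)-1-{3-[(1R,2E,5S)-5-hydroxy-1,7-bis[4-(methoxymethoxy)phenyl]hept-2-en-1-yl]-6-methoxy-2,4-bis(methoxymethoxy)phenyl}-3-[4-(methoxymethoxy)phenyl]prop-2-en-1-one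
Product: 18 epicalyxin B, (2E)-1-{2,4-dihydroxy-3-[(1R,2E,5S)-5-hydroxy-1,7-bis(4-hydroxyphenyl)hept-2-en-1-yl]-6-methoxyphenyl}-3-(4-hydroxyphenyl)prop-2-en-1-one
Conditions: 3 M aq. HCl, MeOH, rt
Reagents that add atoms: none
Why: Acid-catalysed acetal exchange with methanol should remove all five aryl MOM ethers under conditions established for 2'-hydroxy-6'-methoxychalcones; no bond at C3 or C7 is broken.

**Compound list**

1 | 4-hydroxybenzaldehyde | O=Cc1ccc(O)cc1 | starting material
2 | 4-(methoxymethoxy)benzaldehyde | COCOc1ccc(C=O)cc1 | intermediate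
3 | diethyl allylphosphonate | C=CCP(=O)(OCC)OCC | starting material
4 | (E)-1-(buta-1,3-dien-1-yl)-4-(methoxymethoxy)benzene | C=C/C=C/c1ccc(OCOC)cc1 | intermediate
5 | diethyl [2-(methoxy(methyl)amino)-2-oxoethyl]phosphonate | CCOP(=O)(CC(=O)N(C)OC)OCC | starting material
6 | (2E)-N-methoxy-3-[4-(methoxymethoxy)phenyl]-N-methylprop-2-enamide | CON(C)C(=O)/C=C/c1ccc(OCOC)cc1 | intermediate
7 | methyl 3-(4-hydroxyphenyl)propanoate | COC(=O)CCc1ccc(O)cc1 | starting material
8 | methyl 3-[4-(methoxymethoxy)phenyl]propanoate | COCOc1ccc(CCC(=O)OC)cc1 | intermediate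
9 | 3-[4-(methoxymethoxy)phenyl]propanal | COCOc1ccc(CCC=O)cc1 | intermediate
10 | 5-methoxybenzene-1,3-diol (5-methoxyresorcinol) | COc1cc(O)cc(O)c1 | starting material
11 | 1-methoxy-3,5-bis(methoxymethoxy)benzene | COCOc1cc(OC)cc(OCOC)c1 | intermediate
12 | [4-methoxy-2,6-bis(methoxymethoxy)phenyl]lithium | [Li]c1c(OCOC)cc(OC)cc1OCOC | intermediate
13 | [4-methoxy-2,6-bis(methoxymethoxy)phenyl]zinc chloride | Cl[Zn]c1c(OCOC)cc(OC)cc1OCOC | intermediate
14 | (3S,5E,7R)-7-[4-methoxy-2,6-bis(methoxymethoxy)phenyl]-1,7-bis[4-(methoxymethoxy)phenyl]hept-5-en-3-ol | COc1cc(OCOC)c([C@H](/C=C/C[C@@H](O)CCc2ccc(OCOC)cc2)c2ccc(OCOC)cc2)c(OCOC)c1 | intermediate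
15 | (3S,5E,7R)-7-[3-iodo-4-methoxy-2,6-bis(methoxymethoxy)phenyl]-1,7-bis[4-(methoxymethoxy)phenyl]hept-5-en-3-ol | COc1cc(OCOC)c([C@H](/C=C/C[C@@H](O)CCc2ccc(OCOC)cc2)c2ccc(OCOC)cc2)c(OCOC)c1I | intermediate
16 | lithium (3S,5E,7R)-7-[3-lithio-4-methoxy-2,6-bis(methoxymethoxy)phenyl]-1,7-bis[4-(methoxymethoxy)phenyl]hept-5-en-3-olate | COc1cc(OCOC)c([C@H](/C=C/C[C@@H](O[Li])CCc2ccc(OCOC)cc2)c2ccc(OCOC)cc2)c(OCOC)c1[Li] | intermediate
17 | (2E)-1-{3-[(1R,2E,5S)-5-hydroxy-1,7-bis[4-(methoxymethoxy)phenyl]hept-2-en-1-yl]-6-methoxy-2,4-bis(methoxymethoxy)phenyl}-3-[4-(methoxymethoxy)phenyl]prop-2-en-1-one | COc1cc(OCOC)c([C@H](/C=C/C[C@@H](O)CCc2ccc(OCOC)cc2)c2ccc(OCOC)cc2)c(OCOC)c1C(=O)/C=C/c1ccc(OCOC)cc1 | intermediate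
18 | epicalyxin B | COc1cc(O)c([C@H](/C=C/C[C@@H](O)CCc2ccc(O)cc2)c2ccc(O)cc2)c(O)c1C(=O)/C=C/c1ccc(O)cc1 | target

**Step count and risks**

Total: 10 steps. Longest linear sequence: 6 steps (steps 1, 2, 7, 8, 9, 10).

Steps most likely to fail:

1. Step 7 (Proposed new method). The aryl group may be delivered to C5 instead of C7 (1,2-arylation). Facial control in the oxidative cyclization may be too weak, lowering enantiomeric purity at C3 and the 3,7-relationship. Slow transmetalation of the hindered arylzinc may let diene oligomerisation take over. The fallback uses known chemistry, sets out from 9, 2 and arylzinc 13, and comes back to the route at 14. Brown allylation of 9 with (+)-Ipc2B(allyl) (Et2O, −78 °C; NaOH, H2O2) should give (3S)-1-[4-(methoxymethoxy)phenyl]hex-5-en-3-ol F1. In parallel, Horner–Wadsworth–Emmons reaction of 2 with triethyl phosphonoacetate should give ethyl (2E)-3-[4-(methoxymethoxy)phenyl]prop-2-enoate F2. Reduction with iBu2AlH gives (2E)-3-[4-(methoxymethoxy)phenyl]prop-2-en-1-ol F3, and ClCO2Me/pyridine gives methyl (2E)-3-[4-(methoxymethoxy)phenyl]prop-2-en-1-yl carbonate F4. Branched-selective iridium-catalysed asymmetric allylic arylation of F4 with arylzinc 13 ([Ir(cod)Cl]2, chiral phosphoramidite, THF) should give 5-methoxy-1,3-bis(methoxymethoxy)-2-{(1R)-1-[4-(methoxymethoxy)phenyl]prop-2-en-1-yl}benzene F5. E-selective cross-metathesis of F1 with F5 (second-generation Hoveyda–Grubbs catalyst, CH2Cl2, 40 °C) then forms C5=C6 and returns to 14.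

2. Step 9. The hindered aryllithium may add slowly, so that proton transfer (from C7–H or the amide) or conjugate addition competes with carbonyl addition. The fallback sets out from 15 and comes back at 17. Stille coupling of 15 with Bu3Sn(C(OEt)=CH2) (Pd(PPh3)4, CuI, CsF, DMF) should give (3S,5E,7R)-7-[3-(1-ethoxyethenyl)-4-methoxy-2,6-bis(methoxymethoxy)phenyl]-1,7-bis[4-(methoxymethoxy)phenyl]hept-5-en-3-ol F6. Brief treatment with oxalic acid on wet silica gel should hydrolyse it to 1-{3-[(1R,2E,5S)-5-hydroxy-1,7-bis[4-(methoxymethoxy)phenyl]hept-2-en-1-yl]-6-methoxy-2,4-bis(methoxymethoxy)phenyl}ethan-1-one F7. Claisen–Schmidt condensation of F7 with aldehyde 2 (KOH, MeOH, rt) returns to 17.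

3. Step 10. Protic acid may close the 2'-hydroxychalcone to the flavanone, and reversible ionisation at the doubly benzylic, allylic C7 may erode its configuration. The fallback sets out from 17 and comes back at 18. TMSOTf with 2,2'-bipyridyl (CH2Cl2, 0 °C) should exchange each aryl MOM ether for a trimethylsilyl ether without protic acid, the C3 hydroxyl being silylated as well. This gives (2E)-1-{3-[(1R,2E,5S)-1,7-bis{4-[(trimethylsilyl)oxy]phenyl}-5-[(trimethylsilyl)oxy]hept-2-en-1-yl]-6-methoxy-2,4-bis[(trimethylsilyl)oxy]phenyl}-3-{4-[(trimethylsilyl)oxy]phenyl}prop-2-en-1-one F8, which water in THF with a trace of citric acid at rt should cleave to 18.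

**Further compounds**

F1 | step 7 | (3S)-1-[4-(methoxymethoxy)phenyl]hex-5-en-3-ol | C=CC[C@@H](O)CCc1ccc(OCOC)cc1
F2 | step 7 | ethyl (2E)-3-[4-(methoxymethoxy)phenyl]prop-2-enoate | CCOC(=O)/C=C/c1ccc(OCOC)cc1
F3 | step 7 | (2E)-3-[4-(methoxymethoxy)phenyl]prop-2-en-1-ol | OC/C=C/c1ccc(OCOC)cc1
F4 | step 7 | methyl (2E)-3-[4-(methoxymethoxy)phenyl]prop-2-en-1-yl carbonate | COC(=O)OC/C=C/c1ccc(OCOC)cc1
F5 | step 7 | 5-methoxy-1,3-bis(methoxymethoxy)-2-{(1R)-1-[4-(methoxymethoxy)phenyl]prop-2-en-1-yl}benzene | COc1cc(OCOC)c([C@H](C=C)c2ccc(OCOC)cc2)c(OCOC)c1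
F6 | step 9 | (3S,5E,7R)-7-[3-(1-ethoxyethenyl)-4-methoxy-2,6-bis(methoxymethoxy)phenyl]-1,7-bis[4-(methoxymethoxy)phenyl]hept-5-en-3-ol | COc1cc(OCOC)c([C@H](/C=C/C[C@@H](O)CCc2ccc(OCOC)cc2)c2ccc(OCOC)cc2)c(OCOC)c1C(=C)OCC
F7 | step 9 | 1-{3-[(1R,2E,5S)-5-hydroxy-1,7-bis[4-(methoxymethoxy)phenyl]hept-2-en-1-yl]-6-methoxy-2,4-bis(methoxymethoxy)phenyl}ethan-1-one | COc1cc(OCOC)c([C@H](/C=C/C[C@@H](O)CCc2ccc(OCOC)cc2)c2ccc(OCOC)cc2)c(OCOC)c1C(C)=O
F8 | step 10 | (2E)-1-{3-[(1R,2E,5S)-1,7-bis{4-[(trimethylsilyl)oxy]phenyl}-5-[(trimethylsilyl)oxy]hept-2-en-1-yl]-6-methoxy-2,4-bis[(trimethylsilyl)oxy]phenyl}-3-{4-[(trimethylsilyl)oxy]phenyl}prop-2-en-1-one | COc1cc(O[Si](C)(C)C)c([C@H](/C=C/C[C@@H](O[Si](C)(C)C)CCc2ccc(O[Si](C)(C)C)cc2)c2ccc(O[Si](C)(C)C)cc2)c(O[Si](C)(C)C)c1C(=O)/C=C/c1ccc(O[Si](C)(C)C)cc1
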